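**Conventions and assumption (remark on the chemistry).** Elemane numbering is used throughout: ring C5–C10; vinyl C1=C2 and methyl C14 on C10; C3=C4–C15 on C5; C11(=C13)–C12 on C7. β is the ring face that carries the C10 methyl group. (E)-3-Methylpent-2-en-4-yn-1-ol (1) and dimethyl (S)-malate (4) are assumed to be bought as single isomers.

## Analysis of the target

Compound 31 is an elemanolide: a cyclohexane (C5–C10) cis-fused at C7–C8 to an α-methylene-γ-butyrolactone (O–C8, C12=O, C11=C13). All six ring carbons are stereogenic and contiguous. The C10 methyl, the C5 2-propenyl unit, the C6 isobutyrate, the C7–C11 bond and the lactone oxygen on C8 are β; the C9 acetate and the C10 vinyl group are α. The all-cis array C5/C6/C7 and the 1,3,5-cis set O6/O8/C14 are not the thermodynamically preferred arrangement, so they have to be made under kinetic control and cannot be repaired by equilibration. Sensitive functions are the methylene lactone (Michael acceptor), three esters of two kinds on defined oxygens, a β-acyloxy carbonyl relationship in every ketone-level intermediate (E1cB), and the 1,5-diene C2=C1–C10–C5–C4=C3, which forbids prolonged heating. Four C=C bonds of different substitution must be told apart by any oxidant. The plan rests on one feature: O–C8 and O–C9 are trans, and O–C8 is cis to C11 on C7. That is exactly the result of anti opening, at C8, of an 8α,9α-epoxide by the C12 carboxylic acid.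

## Retrosynthetic reasoning

**31 ⇒ 30 (C4=C3).** The exocyclic methylene is cut first to give ketone 30. The 2-propenyl alkene is the most electron-rich C=C of 31 and would not survive a peracid; as a ketone it is inert to the oxidation. The forward step must methylenate one ketone among five carbonyl groups without base.

**30 ⇒ 29 (O9–acetyl).** The C9 acetate is removed to the free 9α-alcohol 29, because this hydroxyl is the one the lactonisation leaves behind. The forward step is a simple acylation.

**29 ⇒ 27 (O–C8 and O–C9).** Both C–O bonds on C8 and C9 are cut back to the C8=C9 alkene of acid 27. No other disconnection sets two stereocentres and the lactone ring from an achiral alkene with the configuration enforced by mechanism (anti opening by a β-tethered acid). The forward step needs α-face oxygen transfer and chemoselectivity for the ring alkene.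

**27 ⇒ 26 ⇒ 25 ⇒ 24 ⇒ 23 (functional group level).** The C4 ketone comes from a C4 carbinol (26) that serves earlier as a traceless stereocontrol element. The acid comes from a tert-butyl ester (25), which cannot lactonise onto O6. The C10 vinyl group comes from an alkyne (24, 23). A silyl alkyne keeps the two unsaturated groups on C10 different, so C10 stays a defined stereocentre during ring closure.

**23 ⇒ 22 (C8=C9).** The only ring C=C is opened by a metathesis disconnection. This leaves an open chain (22) whose stereocentres can be made by acyclic stereocontrol, and the ring closure itself creates no stereocentre.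

**22 ⇒ 21 ⇒ 20 ⇒ 13 + 17 (C6–C7).** After removal of the two acyl groups, the C6–C7 bond is cut between an aldehyde carbon (lactol 13) and the γ-carbon of a 2-(alkoxycarbonyl)allyl metal from bromide 17. This single bond brings in C7, the acrylate and the C8 vinyl group and sets C6 and C7. The forward addition must be 6,7-syn and anti-Felkin with respect to C5, which is the intrinsic preference of a (Z)-γ-substituted allyl metal.

**13 ⇒ 12 ⇒ 11 ⇒ 8 (C5–C10).** The bond between the two most hindered carbons is cut by an ester enolate Claisen disconnection of allylic ester 8. The rearrangement forms the quaternary centre and C5 together through a chair, and the C4 hydroxyl of the acid part (chelated dianion) controls the face. The lactone 11 is the natural resting form of the product.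

**8 ⇒ 7 + 3; 17 ⇒ 16 ⇒ 14 + 15.** Ester 8 is split into acid 7 (from 4 via 5 and 6, which supplies C4, C5, C6, C15 and the controlling stereocentre) and the enynol 3 (from 1, which supplies C1, C2, C9, C10, C14). Bromide 17 comes from the Baylis–Hillman adduct 16 of acrolein (14) and tert-butyl acrylate (15).

## Alternatives that were turned down

**Alternative 1:** Disconnection of C6–C7 with the lactone already present as a butenolide. In the forward step SmI2 reduces the C6 aldehyde of the open-chain butenolide aldehyde A1 to a ketyl, which adds to the butenolide β-carbon C7 and gives the 6-hydroxy lactone A2.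
- For: the carbocycle closes under mild, neutral conditions, and cis ring fusion follows from the five-membered acceptor. No peracid is used, so the 2-propenyl group can be carried unmasked; on this point the alternative is stronger than the chosen route, which needs a ketone mask and a late methylenation.
- Against: A1 must already hold C8, C9, C10 and C5 on an open chain, with the quaternary C10 between two stereocentres and an epimerisable α-branched aldehyde. The orientation of O6 is decided by the ketyl geometry, where the samarium-bound oxygen normally turns away from the unsaturated carbonyl unit; 31 needs O6 syn to C11, which cannot be taken for granted. A2 lacks C13, so an enolate methylenation of the lactone and exchange of two silyl ethers for acetates plus acylation of O6 follow, at least five steps after ring closure.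
- Comparison: the chosen strategy sets C8 and C9 together by a stereospecific anti opening and ends two steps after the key step with all acyl groups in place.

**Alternative 2:** Disconnection of C7–C8 and O–C12. In the forward step CrCl2 turns the allylic bromide A3 into an allylchromium that adds through C7 to the C8 aldehyde; the divalent chromium step is followed by attack of the C8 alkoxide on the methyl ester to give lactone A4.
- For: two rings, two stereocentres and the exocyclic methylene form in one step, and the 2-propenyl group needs no mask. In bond-forming power at the key step this alternative is stronger than the chosen one, which closes only the lactone.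
- Against: A3 carries C5, C6, C9 and C10 on an open chain, with an α-alkoxy aldehyde that epimerises easily and a (Z)-2-(bromomethyl)enoate next to a silyloxy stereocentre, which is hard to make by allylic bromination of a hindered Baylis–Hillman adduct. The configuration at C8 depends on which aldehyde face the allylchromium meets; the mechanism does not enforce it. Afterwards the PMB ether and the TBS ether must be exchanged for acetate and isobutyrate on a nucleophile-sensitive methylene lactone (four steps).
- Comparison: the chosen route uses the same acrylate-allyl metal chemistry intermolecularly on a simpler aldehyde, and obtains C8/C9 from an alkene with the sense of opening fixed by the tether.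

**Alternative 3:** Disconnection of C7–C11 with radical closure of the lactone. In the forward step Mn(OAc)3 oxidises the C8 malonate of the silyl enol ether A5 to a radical that adds 5-exo to C7; the trivalent manganese then oxidises the α-silyloxy radical so that C6 emerges as a ketone in lactone A6.
- For: 5-exo closure guarantees the cis ring fusion, as reliably as the anti opening of the chosen route. Both acetates are already in place, and the tert-butyl ester on C11 allows a clean decarboxylative methylenation.
- Against: A5 is the silyl enol ether of a β-acyloxy ketone, so generating it towards C7 without E1cB loss of the malonate is doubtful. The electrophilic malonyl radical and the oxidant can also attack the 2-propenyl and vinyl groups or the enol ether directly. A6 has a C6 ketone next to C5, which can epimerise or move the C3=C4 alkene into conjugation, and it still needs a face-selective reduction to the axial 6β-alcohol, acylation and methylenation (three to four steps).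
- Comparison: the chosen route fixes C6 before the ring exists, in an open-chain addition with a predictable sense, and its key step uses a closed-shell oxidant that discriminates the alkenes by electron density.

Key step: step 19

## Route

Step 1
Reactants: 1 (E)-3-methylpent-2-en-4-yn-1-ol
Product: 3 (E)-3-methyl-5-(trimethylsilyl)pent-2-en-4-yn-1-ol, via bis-silyl ether 2 (not isolated)
Conditions: n-BuLi (2.2 equiv), THF, −78 °C; Me3SiCl (2.3 equiv), −78 °C → rt; 1 M HCl, rt
Reagents that add atoms: chlorotrimethylsilane, C[Si](C)(C)Cl
Why: Double deprotonation (alkoxide, acetylide) and bis-silylation; the O–Si bond of 2 is hydrolysed in the acidic work-up while the C–Si bond stays, which caps the alkyne against base in step 6 and against metathesis in step 14; the (E)-alkene is untouched.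

Step 2
Reactants: 4 dimethyl (S)-malate
Product: 5 methyl (S)-3,4-dihydroxybutanoate
Conditions: BH3·SMe2 (1.05 equiv), NaBH4 (5 mol%), THF, rt; MeOH quench
Reagents that add atoms: none
Why: Borane reduction catalysed by NaBH4 is directed by the free α-hydroxyl, so only the ester next to the carbinol is reduced (hydroxyl-directed chemoselective ester reduction); the stereocentre is not involved.

Step 3
Reactants: 5 methyl (S)-3,4-dihydroxybutanoate
Product: 6 methyl (S)-3-hydroxy-4-(trityloxy)butanoate
Conditions: TrCl (1.1 equiv), Et3N, DMAP (cat.), CH2Cl2, 0 °C → rt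
Reagents that add atoms: trityl chloride, ClC(c1ccccc1)(c1ccccc1)c1ccccc1
Why: Trityl chloride reacts only with the primary hydroxyl for steric reasons; trityl is chosen because it cannot migrate to the neighbouring alkoxide in step 6 and leaves under mild acid.

Step 4
Reactants: 6 methyl (S)-3-hydroxy-4-(trityloxy)butanoate
Product: 7 (S)-3-hydroxy-4-(trityloxy)butanoic acid
Conditions: LiOH, THF/H2O, 0 °C; 1 M HCl to pH 4, 0 °C
Reagents that add atoms: lithium hydroxide (aqueous), [Li+].[OH-]
Why: Saponification of a methyl ester at 0 °C; the β-hydroxy acid does not undergo retro-aldol cleavage under these conditions and careful acidification spares the trityl ether.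

Step 5
Reactants: 7 (S)-3-hydroxy-4-(trityloxy)butanoic acid; 3 (E)-3-methyl-5-(trimethylsilyl)pent-2-en-4-yn-1-ol
Product: 8 (2E)-3-methyl-5-(trimethylsilyl)pent-2-en-4-yn-1-yl (3S)-3-hydroxy-4-(trityloxy)butanoate
Conditions: EDC·HCl (1.2 equiv), DMAP (0.1 equiv), CH2Cl2, 0 °C → rt
Reagents that add atoms: none
Why: Steglich-type carbodiimide esterification; the primary allylic alcohol 3 outcompetes the hindered secondary β-hydroxyl of 7, so self-condensation should stay minor.

Step 6
Reactants: 8 (2E)-3-methyl-5-(trimethylsilyl)pent-2-en-4-yn-1-yl (3S)-3-hydroxy-4-(trityloxy)butanoate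
Product: 11 (3R,4S)-4-hydroxy-3-[(3R)-3-methyl-5-(trimethylsilyl)pent-1-en-4-yn-3-yl]oxolan-2-one (cis lactone; lactone C2 = C6, C3 = C5, C4 = C4, C5 = C15), via Claisen acid 9 (not isolated), via dihydroxy acid 10 (not isolated)
Conditions: LiN(i-Pr)2 (2.4 equiv), THF, −78 °C → 40 °C; aq. HCl quench; crude in MeOH/CH2Cl2, TsOH·H2O (0.1 equiv), rt
Reagents that add atoms: none
Why: Ester enolate (Ireland-type) Claisen rearrangement of the dilithium alkoxide–enolate: the lithium chelate fixes the enolate geometry (C4 trans to the allylic oxygen) and, as in a Fráter–Seebach alkylation, leaves the face anti to CH2OTr open, which sets C5 (R). In the chair the (E)-alkene carries CH3 axial and the alkynyl group equatorial, so C10 (R) forms with CH3 and the C4 branch cis on the later ring and the new vinyl group becomes C9. Acid then cleaves the trityl ether and the γ-hydroxy acid 10 lactonises, which ties up C6 and C15 for the next steps.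

Step 7
Reactants: 11 hydroxy lactone
Product: 12 (3R,4S)-4-[(tert-butyldimethylsilyl)oxy]-3-[(3R)-3-methyl-5-(trimethylsilyl)pent-1-en-4-yn-3-yl]oxolan-2-one
Conditions: TBSOTf (1.3 equiv), 2,6-lutidine, CH2Cl2, 0 °C
Reagents that add atoms: tert-butyldimethylsilyl triflate, CC(C)(C)[Si](C)(C)OS(=O)(=O)C(F)(F)F
Why: Silylation of the hindered secondary alcohol with the triflate; the bulky, poorly coordinating OTBS group later blocks chelation through O4 in step 11 and marks O4 for the late oxidation.

Step 8
Reactants: 12 silyloxy lactone
Product: 13 (3R,4S)-4-[(tert-butyldimethylsilyl)oxy]-3-[(3R)-3-methyl-5-(trimethylsilyl)pent-1-en-4-yn-3-yl]oxolan-2-ol (lactol, both anomers)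
Conditions: i-Bu2AlH (1.1 equiv), CH2Cl2, −78 °C; aq. potassium sodium tartrate
Reagents that add atoms: none
Why: Half-reduction of a γ-lactone to the lactol at −78 °C through a stable aluminium hemiacetal; C5 is not epimerised under these non-basic conditions.

Step 9
Reactants: 14 acrolein; 15 tert-butyl acrylate
Product: 16 tert-butyl 3-hydroxy-2-methylidenepent-4-enoate (racemic)
Conditions: DABCO (0.3 equiv), excess 15, 0 °C → rt
Reagents that add atoms: none
Why: Baylis–Hillman reaction: the DABCO–acrylate zwitterion adds to the aldehyde carbon of acrolein; the new carbinol centre is racemic and is destroyed in step 10.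

Step 10
Reactants: 16 tert-butyl 3-hydroxy-2-methylidenepent-4-enoate
Product: 17 tert-butyl (2Z)-2-(bromomethyl)penta-2,4-dienoate
Conditions: PBr3 (0.4 equiv), Et2O, −10 → 0 °C; used fresh
Reagents that add atoms: phosphorus tribromide, BrP(Br)Br
Why: Allylic bromination with transposition (SN2') gives the conjugated dienoate with the bromomethyl group cis to the vinyl group, the preferred geometry of 2-(bromomethyl)alk-2-enoates.

Step 11
Reactants: 13 lactol; 17 tert-butyl (2Z)-2-(bromomethyl)penta-2,4-dienoate
Product: 20 tert-butyl (3S,4R,5S,6S)-6-[(tert-butyldimethylsilyl)oxy]-3-ethenyl-4,7-dihydroxy-2-methylidene-5-[(3R)-3-methyl-5-(trimethylsilyl)pent-1-en-4-yn-3-yl]heptanoate (heptanoate C3 = C7, C4 = C6, C5 = C5, C6 = C4, C7 = C15), via open-chain aldehyde 18 (not isolated), via allylindium dibromide 19 (not isolated)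
Conditions: In powder (2 equiv), 17 (2 equiv), THF/H2O 1:1, rt
Reagents that add atoms: none
Why: Barbier-type indium allylation of the lactol through its hydroxy aldehyde tautomer 18; bond formation at the γ-carbon of 19 in a Zimmerman–Traxler chair puts the vinyl group (cis to CH2In) axial, which gives the 6,7-syn relationship. With the quaternary C10 anti to the forming bond, an inside C4 branch would clash syn-pentane-like with that axial vinyl group, so hydrogen sits inside and C4 outside (anti-Felkin), the intrinsic preference of (Z)-γ-substituted allyl metals. This is the all-cis C5/C6/C7 pattern of the later ring; water as cosolvent and the OTBS group disfavour chelation.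

Step 12
Reactants: 20 diol
Product: 21 the 15-O-acetate of 20 (6-OH free)
Conditions: AcCl (1.05 equiv), 2,4,6-collidine, CH2Cl2, −78 °C
Reagents that add atoms: acetyl chloride, CC(=O)Cl
Why: Acetyl chloride with collidine at −78 °C acylates primary hydroxyls selectively; the C6 hydroxyl is secondary and flanked by two branched carbons.

Step 13
Reactants: 21 15-acetate
Product: 22 the 6-O-(2-methylpropanoate) of 21 (open-chain triene-yne with 15-OAc, 4-OTBS, tert-butyl ester)
Conditions: (i-PrCO)2O (3 equiv), DMAP (1 equiv), Et3N, CH2Cl2, rt
Reagents that add atoms: isobutyric anhydride, CC(C)C(=O)OC(=O)C(C)C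
Why: DMAP-catalysed acylation of the remaining hindered secondary alcohol; the tert-butyl ester prevents lactonisation of O6 onto C12 and the mild amine base does not deprotonate the doubly allylic C7–H.

Step 14
Reactants: 22 open-chain isobutyrate
Product: 23 cyclohexene (ring C5–C10, C8=C9) with 10β-CH3, 10α-C≡C–SiMe3, 5β-CH(OTBS)CH2OAc, 6β-OCOCHMe2, 7β-C(=CH2)CO2t-Bu
Conditions: second-generation Grubbs catalyst (5–10 mol%), CH2Cl2 (0.005 M), 40 °C
Reagents that add atoms: none
Why: Ring-closing metathesis of the two monosubstituted vinyl groups closes the six-membered ring at C8=C9 with loss of ethene; the 1,1-disubstituted acrylate and the silyl-capped alkyne on a quaternary carbon are much poorer partners for the ruthenium carbene, and no stereocentre is touched.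

Step 15
Reactants: 23 silyl alkyne
Product: 24 the terminal alkyne (10α-C≡CH; otherwise as 23)
Conditions: AgNO3 (0.1 equiv), MeOH/H2O/CH2Cl2, rt
Reagents that add atoms: none
Why: Silver-catalysed protiodesilylation cleaves only the alkynyl C–Si bond under neutral conditions, leaving the TBS ether, the three esters and the base-sensitive C7–H intact.

Step 16
Reactants: 24 terminal alkyne
Product: 25 the 10α-vinyl compound (C1=C2 in place; 4-OTBS, tert-butyl ester)
Conditions: H2 (1 atm), Pd/CaCO3–Pb(OAc)2 (Lindlar catalyst), quinoline, EtOAc, rt
Reagents that add atoms: none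
Why: Lindlar semi-hydrogenation stops at the alkene for a terminal alkyne; the ring alkene and the 2-substituted acrylate are reduced far more slowly on the poisoned catalyst. C10 now carries the C1=C2 vinyl group with its configuration fixed.

Step 17
Reactants: 25 silyl ether tert-butyl ester
Product: 26 hydroxy acid (4-OH, C12 acid; 15-OAc and 6β-isobutyrate kept)
Conditions: CF3CO2H/H2O 9:1, CH2Cl2, 0 °C → rt
Reagents that add atoms: none
Why: Aqueous trifluoroacetic acid cleaves the tert-butyl ester (loss of 2-methylpropene) and the secondary TBS ether in one operation; acetate and isobutyrate survive, and a primary acetate next to a secondary hydroxyl is the favoured regioisomer, so acyl migration is not expected.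

Step 18
Reactants: 26 hydroxy acid
Product: 27 keto acid, the key-step precursor: cyclohex-8-ene with 10β-CH3, 10α-vinyl, 5β-C(=O)CH2OAc, 6β-OCOCHMe2, 7β-C(=CH2)CO2H
Conditions: Dess–Martin periodinane (1.5 equiv), CH2Cl2, rt
Reagents that add atoms: none
Why: Dess–Martin oxidation of the secondary carbinol under neutral to slightly acidic conditions gives the β-acyloxy ketone without E1cB loss of isobutyrate or epimerisation at C5; the traceless C4 stereocentre is erased here.

Step 19
Reactants: 27 keto acid
Product: 29 9α-hydroxy-8β,12-olide (cis-fused α-methylene lactone; C4 ketone, 15-OAc, 6β-isobutyrate), via epoxy acid 28 (not isolated)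
Conditions: m-CPBA (1.3 equiv), CH2Cl2, 0 °C → rt
Reagents that add atoms: m-chloroperbenzoic acid, O=C(OO)c1cccc(Cl)c1
Why: Concerted (butterfly) oxygen transfer from the peracid to the cis-disubstituted ring alkene is followed by intramolecular SN2 opening of epoxide 28 at C8 by the C12 carboxylic acid, assisted by the m-chlorobenzoic acid set free. The closest known reaction type is peracid epoxidation of cyclohex-2-enylacetic acids with in situ γ-lactonisation, the oxygen analogue of iodolactonisation. The lactone ring closes in the 5-exo-tet mode (O attacks C8 and the breaking C8–O bond is exocyclic to the new ring); attack at C9 would need a bridged six-membered lactone. C9 is set by the face of epoxidation: in the half-chair with the C5 acyl group equatorial, the pseudoaxial C10 methyl and the axial C6 isobutyrate, together with the C7 side chain, screen the β face, so oxygen is delivered to the α face. C8 is set by inversion: the acid is tethered on the β face and can only open the α-epoxide anti, which gives the cis ring fusion and the trans-diaxial 8β-O/9α-OH pair expected from the Fürst–Plattner rule. The step needs chemoselectivity for C8=C9 and α-face selectivity: the acrylic acid alkene is electron-poor, the vinyl group is monosubstituted and neopentyl, the 2-propenyl group is present only as a ketone whose Baeyer–Villiger oxidation is slow at 0 °C, and the β substituents at C6, C7 and C10 direct the peracid to the α face.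

Step 20
Reactants: 29 hydroxy lactone
Product: 30 9α-acetate (C4 ketone)
Conditions: Ac2O, pyridine, DMAP (cat.), CH2Cl2, 0 °C → rt
Reagents that add atoms: acetic anhydride, CC(=O)OC(C)=O
Why: DMAP-catalysed acetylation of the axial, neopentyl-type C9 hydroxyl; pyridine is too weak a base to trigger E1cB loss of the β-isobutyrate or conjugate addition to the methylene lactone at 0 °C.

Step 21
Reactants: 30 keto lactone
Product: 31 target, 9α,15-diacetoxy-6β-(2-methylpropanoyloxy)elema-1,3,11(13)-trien-12,8β-olide (CNP0500052.1)
Conditions: Zn, CH2Br2, TiCl4, THF/CH2Cl2, 0 °C → rt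
Reagents that add atoms: dibromomethane, BrCBr
Why: Lombardo–Takai methylenation: the gem-dizinc/titanium reagent is nucleophilic but not basic, so it converts the hindered, enolisable α-acyloxy ketone into the 1,1-disubstituted alkene without epimerising C5, eliminating the β-isobutyrate or attacking the esters and the lactone.

## Compound list

1 | (E)-3-methylpent-2-en-4-yn-1-ol | C#C/C(C)=C/CO | starting material
2 | (E)-trimethyl{[3-methyl-5-(trimethylsilyl)pent-2-en-4-yn-1-yl]oxy}silane | C[Si](C)(C)C#C/C(C)=C/CO[Si](C)(C)C | intermediate (not isolated)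
3 | (E)-3-methyl-5-(trimethylsilyl)pent-2-en-4-yn-1-ol | C[Si](C)(C)C#C/C(C)=C/CO | intermediate
4 | dimethyl (S)-malate | COC(=O)C[C@H](O)C(=O)OC | starting material
5 | methyl (S)-3,4-dihydroxybutanoate | COC(=O)C[C@H](O)CO | intermediate
6 | methyl (S)-3-hydroxy-4-(trityloxy)butanoate | COC(=O)C[C@H](O)COC(c1ccccc1)(c1ccccc1)c1ccccc1 | intermediate
7 | (S)-3-hydroxy-4-(trityloxy)butanoic acid | OC(=O)C[C@H](O)COC(c1ccccc1)(c1ccccc1)c1ccccc1 | intermediate
8 | (2E)-3-methyl-5-(trimethylsilyl)pent-2-en-4-yn-1-yl (3S)-3-hydroxy-4-(trityloxy)butanoate | C[Si](C)(C)C#C/C(C)=C/COC(=O)C[C@H](O)COC(c1ccccc1)(c1ccccc1)c1ccccc1 | intermediate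
9 | (2R,3S)-3-hydroxy-2-[(3R)-3-methyl-5-(trimethylsilyl)pent-1-en-4-yn-3-yl]-4-(trityloxy)butanoic acid | C[Si](C)(C)C#C[C@](C)(C=C)[C@@H](C(=O)O)[C@H](O)COC(c1ccccc1)(c1ccccc1)c1ccccc1 | intermediate (not isolated)
10 | (2R,3S)-3,4-dihydroxy-2-[(3R)-3-methyl-5-(trimethylsilyl)pent-1-en-4-yn-3-yl]butanoic acid | C[Si](C)(C)C#C[C@](C)(C=C)[C@@H](C(=O)O)[C@H](O)CO | intermediate (not isolated)
11 | (3R,4S)-4-hydroxy-3-[(3R)-3-methyl-5-(trimethylsilyl)pent-1-en-4-yn-3-yl]oxolan-2-one | C[Si](C)(C)C#C[C@](C)(C=C)[C@H]1C(=O)OC[C@H]1O | intermediate
12 | (3R,4S)-4-[(tert-butyldimethylsilyl)oxy]-3-[(3R)-3-methyl-5-(trimethylsilyl)pent-1-en-4-yn-3-yl]oxolan-2-one | C[Si](C)(C)C#C[C@](C)(C=C)[C@H]1C(=O)OC[C@H]1O[Si](C)(C)C(C)(C)C | intermediate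
13 | (3R,4S)-4-[(tert-butyldimethylsilyl)oxy]-3-[(3R)-3-methyl-5-(trimethylsilyl)pent-1-en-4-yn-3-yl]oxolan-2-ol (anomers) | C[Si](C)(C)C#C[C@](C)(C=C)[C@H]1C(O)OC[C@H]1O[Si](C)(C)C(C)(C)C | intermediate
14 | acrolein | C=CC=O | starting material
15 | tert-butyl acrylate | C=CC(=O)OC(C)(C)C | starting material
16 | tert-butyl 3-hydroxy-2-methylidenepent-4-enoate (racemic) | C=CC(O)C(=C)C(=O)OC(C)(C)C | intermediate
17 | tert-butyl (2Z)-2-(bromomethyl)penta-2,4-dienoate | C=C/C=C(\CBr)C(=O)OC(C)(C)C | intermediate
18 | open-chain hydroxy aldehyde tautomer of 13 (C6 aldehyde, 15-OH, 4-OTBS) | C[Si](C)(C)C#C[C@](C)(C=C)[C@@H](C=O)[C@@H](CO)O[Si](C)(C)C(C)(C)C | intermediate (not isolated)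
19 | [(2Z)-2-(tert-butoxycarbonyl)penta-2,4-dien-1-yl]indium dibromide | C=C/C=C(\C[In](Br)Br)C(=O)OC(C)(C)C | intermediate (not isolated)
20 | tert-butyl (3S,4R,5S,6S)-6-[(tert-butyldimethylsilyl)oxy]-3-ethenyl-4,7-dihydroxy-2-methylidene-5-[(3R)-3-methyl-5-(trimethylsilyl)pent-1-en-4-yn-3-yl]heptanoate | C[Si](C)(C)C#C[C@](C)(C=C)[C@@H]([C@H](O)[C@@H](C=C)C(=C)C(=O)OC(C)(C)C)[C@@H](CO)O[Si](C)(C)C(C)(C)C | intermediate
21 | 15-O-acetate of 20 | C[Si](C)(C)C#C[C@](C)(C=C)[C@@H]([C@H](O)[C@@H](C=C)C(=C)C(=O)OC(C)(C)C)[C@@H](COC(C)=O)O[Si](C)(C)C(C)(C)C | intermediate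
22 | 6-O-(2-methylpropanoate) of 21 | C[Si](C)(C)C#C[C@](C)(C=C)[C@@H]([C@H](OC(=O)C(C)C)[C@@H](C=C)C(=C)C(=O)OC(C)(C)C)[C@@H](COC(C)=O)O[Si](C)(C)C(C)(C)C | intermediate
23 | cyclohex-8-ene: 10β-CH3, 10α-C≡C–SiMe3, 5β-CH(OTBS)CH2OAc, 6β-OCOCHMe2, 7β-C(=CH2)CO2t-Bu | C[Si](C)(C)C#C[C@]1(C)C=C[C@@H](C(=C)C(=O)OC(C)(C)C)[C@@H](OC(=O)C(C)C)[C@H]1[C@@H](COC(C)=O)O[Si](C)(C)C(C)(C)C | intermediate
24 | as 23 with 10α-C≡CH | C#C[C@]1(C)C=C[C@@H](C(=C)C(=O)OC(C)(C)C)[C@@H](OC(=O)C(C)C)[C@H]1[C@@H](COC(C)=O)O[Si](C)(C)C(C)(C)C | intermediate
25 | as 23 with 10α-vinyl | C=C[C@]1(C)C=C[C@@H](C(=C)C(=O)OC(C)(C)C)[C@@H](OC(=O)C(C)C)[C@H]1[C@@H](COC(C)=O)O[Si](C)(C)C(C)(C)C | intermediate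
26 | hydroxy acid: 10α-vinyl, 5β-CH(OH)CH2OAc, 6β-OCOCHMe2, 7β-C(=CH2)CO2H, C8=C9 | C=C[C@]1(C)C=C[C@@H](C(=C)C(=O)O)[C@@H](OC(=O)C(C)C)[C@H]1[C@@H](COC(C)=O)O | intermediate
27 | keto acid (key-step precursor): 5β-C(=O)CH2OAc, 6β-OCOCHMe2, 7β-C(=CH2)CO2H, C8=C9, 10β-CH3, 10α-vinyl | C=C[C@]1(C)C=C[C@@H](C(=C)C(=O)O)[C@@H](OC(=O)C(C)C)[C@H]1C(=O)COC(C)=O | intermediate
28 | 8α,9α-epoxide of 27 | C=C[C@]1(C)[C@@H]2O[C@@H]2[C@@H](C(=C)C(=O)O)[C@@H](OC(=O)C(C)C)[C@H]1C(=O)COC(C)=O | intermediate (not isolated)
29 | 9α-hydroxy-8β,12-olide with C4 ketone (key-step product) | C=C[C@]1(C)[C@H](O)[C@H]2OC(=O)C(=C)[C@H]2[C@@H](OC(=O)C(C)C)[C@H]1C(=O)COC(C)=O | intermediate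
30 | 9α-acetate of 29 | C=C[C@]1(C)[C@H](OC(C)=O)[C@H]2OC(=O)C(=C)[C@H]2[C@@H](OC(=O)C(C)C)[C@H]1C(=O)COC(C)=O | intermediate
31 | 9α,15-diacetoxy-6β-(2-methylpropanoyloxy)elema-1,3,11(13)-trien-12,8β-olide (CNP0500052.1) | C=C[C@]1(C)[C@H](OC(C)=O)[C@H]2OC(=O)C(=C)[C@H]2[C@@H](OC(=O)C(C)C)[C@H]1C(=C)COC(C)=O | target

## Step count and least certain steps

Total: 21 steps. Longest linear sequence: 18 steps (4 → 31 through steps 2–8 and 11–21).

**Step 19 (key step).** Oxygen transfer may lose its facial selectivity, for example if the carboxylic acid guides the peracid to the β face by hydrogen bonding or if the half-chair with the C7 side chain pseudoaxial reacts. The peracid may also slowly oxidise the α-acyloxy ketone (Baeyer–Villiger) or the vinyl group on long exposure. Fallback: the two events are separated and the peracid and the free acid are avoided. From 25, HF·pyridine frees O4 to give the 4-hydroxy tert-butyl ester F1, and Dess–Martin oxidation gives the 4-keto tert-butyl ester F2. Dimethyldioxirane in acetone at 0 °C, a neutral oxidant that neither hydrogen-bonds to an acid nor performs Baeyer–Villiger chemistry, should give the 8α,9α-epoxy ester F3. Trifluoroacetic acid in CH2Cl2 then lets the ester carbonyl open the protonated epoxide at C8 with loss of 2-methylpropene, which comes back to 29.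

**Step 11.** Facial selectivity with respect to C5 may erode, because the free 15-hydroxyl of the open-chain tautomer could bind indium together with the aldehyde oxygen and pull C4 into the inside position (Felkin isomer). The hindered lactol may also open too slowly. Fallback: the metal is changed to boron, whose shorter B–O and B–C bonds tighten the chair and enlarge the syn-pentane penalty of the Felkin arrangement. From 16, acetylation (Ac2O, DMAP) gives the allylic acetate F4. Borylation with B2pin2 and catalytic Pd2(dba)3 with allylic transposition gives the allylboronate F5, with the vinyl group again cis to the CH2–metal carbon. F5 is added to lactol 13 (toluene, 50 °C, or catalytic Sc(OTf)3 at low temperature), and hydrolysis of the borate comes back to 20.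

**Step 6.** The rearrangement to a quaternary centre may be slow, so that the lithium enolate fragments to a ketene before it rearranges, or the chelate may give incomplete facial control. Fallback: reagent control replaces chelate control. From 8, TBSOTf and 2,6-lutidine give the 3-O-silyl ester F6. Its boron ketene acetal, formed with a chiral 2-bromo-4,5-diphenyl-1,3-bis(arylsulfonyl)-1,3,2-diazaborolidine and i-Pr2NEt in CH2Cl2, should rearrange at −20 °C to the silyloxy acid F7. Formic acid in ether removes the trityl group and the hydroxy acid closes to lactone 12.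

**Step 14.** Ring closure may be slow because both vinyl groups are hindered (one on a quaternary carbon, one next to the acylated C6), which leaves time for catalyst decay, oligomerisation or carbene addition to the silyl alkyne. Fallback: the order of ring closure and acylation is changed. From 21, the same catalyst closes the less encumbered free alcohol to the cyclohexenol F8, and isobutyric anhydride with DMAP then gives 23.

**Step 21.** Conversion of the hindered ketone may stall, and the Lewis-acidic titanium may induce loss of the β-isobutyrate. Fallback: a two-stage Peterson olefination. From 30, Me3SiCH2MgCl/CeCl3 at −78 °C adds selectively to the ketone to give the β-hydroxysilane F9, and BF3·OEt2 induces elimination to 31.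

## Further compounds

F1 | step 19 | 4-hydroxy tert-butyl ester (25 without TBS) | C=C[C@]1(C)C=C[C@@H](C(=C)C(=O)OC(C)(C)C)[C@@H](OC(=O)C(C)C)[C@H]1[C@@H](COC(C)=O)O
F2 | step 19 | 4-keto tert-butyl ester (tert-butyl ester of 27) | C=C[C@]1(C)C=C[C@@H](C(=C)C(=O)OC(C)(C)C)[C@@H](OC(=O)C(C)C)[C@H]1C(=O)COC(C)=O
F3 | step 19 | 8α,9α-epoxy keto tert-butyl ester | C=C[C@]1(C)[C@@H]2O[C@@H]2[C@@H](C(=C)C(=O)OC(C)(C)C)[C@@H](OC(=O)C(C)C)[C@H]1C(=O)COC(C)=O
F4 | step 11 | tert-butyl 3-acetoxy-2-methylidenepent-4-enoate | C=CC(OC(C)=O)C(=C)C(=O)OC(C)(C)C
F5 | step 11 | tert-butyl (2E)-2-[(4,4,5,5-tetramethyl-1,3,2-dioxaborolan-2-yl)methyl]penta-2,4-dienoate | C=C/C=C(\CB1OC(C)(C)C(C)(C)O1)C(=O)OC(C)(C)C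
F6 | step 6 | 3-O-TBS ether of ester 8 | C[Si](C)(C)C#C/C(C)=C/COC(=O)C[C@@H](COC(c1ccccc1)(c1ccccc1)c1ccccc1)O[Si](C)(C)C(C)(C)C
F7 | step 6 | 3-O-TBS ether of Claisen acid 9 | C[Si](C)(C)C#C[C@](C)(C=C)[C@@H](C(=O)O)[C@@H](COC(c1ccccc1)(c1ccccc1)c1ccccc1)O[Si](C)(C)C(C)(C)C
F8 | step 14 | cyclohexenol (23 with free 6β-OH) | C[Si](C)(C)C#C[C@]1(C)C=C[C@@H](C(=C)C(=O)OC(C)(C)C)[C@@H](O)[C@H]1[C@@H](COC(C)=O)O[Si](C)(C)C(C)(C)C
F9 | step 21 | β-hydroxysilane from 30 (C4 carbinol bearing CH2SiMe3, C4 configuration open) | C=C[C@]1(C)[C@H](OC(C)=O)[C@H]2OC(=O)C(=C)[C@H]2[C@@H](OC(=O)C(C)C)[C@H]1C(O)(C[Si](C)(C)C)COC(C)=O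
A1 | alternative 1 | open-chain C6 aldehyde carrying the C8 butenolide, O9 and O15 as TBS ethers | C=C[C@](C)([C@H](O[Si](C)(C)C(C)(C)C)[C@H]1OC(=O)C=C1)[C@@H](C=O)C(=C)CO[Si](C)(C)C(C)(C)C
A2 | alternative 1 | 6-hydroxy cis-fused lactone lacking the C13 methylene | C=C[C@]1(C)[C@H](O[Si](C)(C)C(C)(C)C)[C@H]2OC(=O)C[C@H]2[C@@H](O)[C@H]1C(=C)CO[Si](C)(C)C(C)(C)C
A3 | alternative 2 | open-chain C8 aldehyde with (Z)-2-(bromomethyl)enoate, 9-OPMB, 6-OTBS | C=C[C@](C)([C@H](OCc1ccc(OC)cc1)C=O)[C@@H]([C@H](O[Si](C)(C)C(C)(C)C)/C=C(\CBr)C(=O)OC)C(=C)COC(C)=O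
A4 | alternative 2 | cis-fused α-methylene lactone with 9-OPMB and 6-OTBS | C=C[C@]1(C)[C@H](OCc3ccc(OC)cc3)[C@H]2OC(=O)C(=C)[C@H]2[C@@H](O[Si](C)(C)C(C)(C)C)[C@H]1C(=C)COC(C)=O
A5 | alternative 3 | C6 silyl enol ether with C8 tert-butyl malonate | C=C[C@]1(C)[C@H](OC(C)=O)[C@@H](OC(=O)CC(=O)OC(C)(C)C)C=C(O[Si](C)(C)C(C)(C)C)[C@H]1C(=C)COC(C)=O
A6 | alternative 3 | 6-oxo cis-fused lactone with C11 tert-butyl ester | C=C[C@]1(C)[C@H](OC(C)=O)[C@H]2OC(=O)[C@H](C(=O)OC(C)(C)C)[C@H]2C(=O)[C@H]1C(=C)COC(C)=O
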